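**Retrosynthetic overview**

1. The target is a 20-membered lactam ring in which spermidine bridges, through two Z-acrylamides, C9b and C8 of a cis-fused (3R,4aR,9bS)-3-hydroxy-1,2,3,4,4a,9b-hexahydrodibenzofuran.
2. The macrocycle is cut at the central CH2–CH2 bond of its N–CH2–CH2–CH2–CH2–N segment. That bond has a CH2–N on each side, so both cut ends are β-amino acids (N–CH2–CH2–CO2H: a β-alanine amide and an N-Boc-β-alanine) that give unstabilized primary radicals with no β-leaving group. The rigid tricycle with its two Z-alkene arms folds both ends to the same side. The closure is a nickel-electrocatalytic doubly decarboxylative C(sp3)–C(sp3) coupling of the bis(N-hydroxyphthalimide) ester.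
3. Seco-diacid: the Z-cinnamamide comes from Suzuki coupling of the C8 boronate with a (Z)-3-iodoacrylamide fragment; the Z-acrylamide at C9b comes from Still–Gennari olefination of the 9b-aldehyde and coupling with β-alanine ester.
4. Tricycle: arylacetonitrile + 2 methyl acrylate → 4-aryl-4-cyanocyclohexanone → dienone → CuH desymmetrization (quaternary centre) → O-demethylation/oxa-Michael (dihydrofuran ring, C4a) → bulky hydride (C3).
5. Order of ring formation: cyclohexane ring, dihydrofuran ring, 20-membered ring.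

Key step: step 19

Assumption: the starting materials 1, 2, 15, 18 and 22 are purchased, and in step 4 the ligand antipode that delivers (R)-7 is fixed in a pilot run (its mirror image is used if the sense is opposite).

**Route**

Step 1
Reactants: 1 2-(5-bromo-2-methoxyphenyl)acetonitrile; 2 methyl acrylate (2.1 equiv)
Product: 4 methyl 5-(5-bromo-2-methoxyphenyl)-5-cyano-2-oxocyclohexane-1-carboxylate, via cyano pimelate diester 3 (not isolated)
Conditions: KOt-Bu (1.6 equiv), THF, 0 °C → rt; aq. HCl
Reagents that add atoms: none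
Why: Double Michael addition of the benzylic nitrile anion to two acrylates followed in the same pot by Dieckmann condensation builds the cyclohexane ring and the (still achiral) quaternary carbon.

Step 2
Reactants: 4
Product: 5 1-(5-bromo-2-methoxyphenyl)-4-oxocyclohexane-1-carbonitrile
Conditions: 10% aq. H2SO4, AcOH, 100 °C
Reagents that add atoms: none
Why: Acid hydrolysis and decarboxylation of the β-keto ester, under which the hindered tertiary nitrile and the aryl methyl ether should react far more slowly.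

Step 3
Reactants: 5
Product: 6 1-(5-bromo-2-methoxyphenyl)-4-oxocyclohexa-2,5-diene-1-carbonitrile
Conditions: IBX (2-iodoxybenzoic acid, 3–4 equiv), DMSO, 80 °C
Reagents that add atoms: none
Why: Twofold IBX α,β-dehydrogenation of the ketone; the quaternary C4 blocks aromatization, so the symmetric cross-conjugated dienone is the end point.

Step 4
Reactants: 6
Product: 7 (1R)-1-(5-bromo-2-methoxyphenyl)-4-oxocyclohex-2-ene-1-carbonitrile
Conditions: Cu(OAc)2 (5 mol%), (R)-DTBM-SEGPHOS (5.5 mol%), MeSiH(OMe)2 (1.0 equiv), t-BuOH (1.1 equiv), toluene, −40 °C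
Reagents that add atoms: none
Why: Enantiotopic-group-selective CuH conjugate reduction (asymmetric 1,4-hydrosilylation) of a prochiral 4,4-disubstituted cyclohexadienone; the ligated CuH should tell the two enantiotopic C=C bonds apart through the large aryl and the small linear cyano group at C4, which sets the quaternary centre, and over-reduction only returns achiral 5.

Step 5
Reactants: 7
Product: 9 (4aR,9bR)-8-bromo-3-oxo-1,2,3,4,4a,9b-hexahydrodibenzo[b,d]furan-9b-carbonitrile, via phenol enone 8 (not isolated)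
Conditions: BBr3, CH2Cl2, −78 → 0 °C; aq. NaHCO3; then Et3N (cat.), CH2Cl2, rt
Reagents that add atoms: none
Why: Lewis-acid cleavage of the methyl ether frees the phenol, which closes the dihydrofuran by 5-exo-trig intramolecular oxa-Michael addition; only the cis ring fusion is geometrically possible, so the quaternary centre dictates C4a.

Step 6
Reactants: 9
Product: 10 (3R,4aR,9bR)-8-bromo-3-hydroxy-1,2,3,4,4a,9b-hexahydrodibenzo[b,d]furan-9b-carbonitrile
Conditions: Li(s-Bu)3BH, THF, −78 °C; aq. NH4Cl
Reagents that add atoms: none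
Why: Diastereoselective ketone reduction by a bulky trialkylborohydride, which should attack equatorially, away from the axial C4a–O bond, to give the axial alcohol cis to the ring oxygen as is usual for cis-fused hexahydrodibenzofuran-3-ones.

Step 7
Reactants: 10
Product: 11 (3R,4aR,9bR)-8-bromo-3-[(tert-butyldimethylsilyl)oxy]-1,2,3,4,4a,9b-hexahydrodibenzo[b,d]furan-9b-carbonitrile
Conditions: TBSOTf, 2,6-lutidine, CH2Cl2, 0 °C
Reagents that add atoms: tert-butyldimethylsilyl trifluoromethanesulfonate CC(C)(C)[Si](C)(C)OS(=O)(=O)C(F)(F)F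
Why: Silyl triflate/lutidine silylation, chosen because the alcohol is axial and hindered.

Step 8
Reactants: 11
Product: 12 (3R,4aR,9bS)-8-bromo-3-[(tert-butyldimethylsilyl)oxy]-1,2,3,4,4a,9b-hexahydrodibenzo[b,d]furan-9b-carbaldehyde
Conditions: i-Bu2AlH (1.5 equiv), toluene, −78 → −20 °C; then 1 M aq. HCl/THF, 0 °C, short
Reagents that add atoms: water O
Why: Partial reduction of the nitrile to the N-aluminio aldimine and hydrolysis; the aldehyde has no α-hydrogen, so neither epimerization nor β-elimination of the aryloxy group is possible (the change of descriptor at C9b is only a change of CIP priorities).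

Step 9
Reactants: 12
Product: 13 methyl (2Z)-3-[(3R,4aR,9bS)-8-bromo-3-[(tert-butyldimethylsilyl)oxy]-1,2,3,4,4a,9b-hexahydrodibenzo[b,d]furan-9b-yl]prop-2-enoate
Conditions: (CF3CH2O)2P(O)CH2CO2Me, KN(SiMe3)2, 18-crown-6, THF, −78 °C
Reagents that add atoms: methyl 2-[bis(2,2,2-trifluoroethoxy)phosphoryl]acetate COC(=O)CP(=O)(OCC(F)(F)F)OCC(F)(F)F
Why: Still–Gennari variant of the Horner–Wadsworth–Emmons reaction, in which the electron-poor phosphonate makes elimination faster than equilibration and so gives the Z-enoate under kinetic control.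

Step 10
Reactants: 13
Product: 14 (2Z)-3-[(3R,4aR,9bS)-8-bromo-3-[(tert-butyldimethylsilyl)oxy]-1,2,3,4,4a,9b-hexahydrodibenzo[b,d]furan-9b-yl]prop-2-enoic acid
Conditions: LiOH·H2O, THF/MeOH/H2O, 0 °C → rt; 1 M HCl to pH 3
Reagents that add atoms: lithium hydroxide [Li+].[OH-]
Why: Mild saponification; the β-carbon is neopentylic, so conjugate addition of hydroxide and the Z → E isomerization it would cause are not expected.

Step 11
Reactants: 14; 15 methyl 3-aminopropanoate hydrochloride
Product: 16 methyl 3-{[(2Z)-3-[(3R,4aR,9bS)-8-bromo-3-[(tert-butyldimethylsilyl)oxy]-1,2,3,4,4a,9b-hexahydrodibenzo[b,d]furan-9b-yl]prop-2-enoyl]amino}propanoate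
Conditions: DIC, HOBt, Et3N, CH2Cl2, 0 °C → rt
Reagents that add atoms: none
Why: Carbodiimide/HOBt amide coupling installs the β-alanine half of the future butane-1,4-diyl unit.

Step 12
Reactants: 16
Product: 17 methyl 3-{[(2Z)-3-[(3R,4aR,9bS)-3-[(tert-butyldimethylsilyl)oxy]-8-(4,4,5,5-tetramethyl-1,3,2-dioxaborolan-2-yl)-1,2,3,4,4a,9b-hexahydrodibenzo[b,d]furan-9b-yl]prop-2-enoyl]amino}propanoate
Conditions: B2pin2, Pd(dppf)Cl2 (cat.), KOAc, 1,4-dioxane, 80 °C
Reagents that add atoms: bis(pinacolato)diboron CC1(C)OB(OC1(C)C)B1OC(C)(C)C(C)(C)O1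
Why: Miyaura borylation of the aryl bromide, which tolerates the secondary amide, ester and silyl ether.

Step 13
Reactants: 18 benzyl (3-aminopropyl)carbamate; 2 methyl acrylate (1.0 equiv)
Product: 20 methyl 3-[(3-{[(benzyloxy)carbonyl]amino}propyl)(tert-butoxycarbonyl)amino]propanoate, via secondary amino ester 19 (not isolated)
Conditions: MeOH, 0 °C → rt; then Boc2O, rt
Reagents that add atoms: di-tert-butyl dicarbonate CC(C)(C)OC(=O)OC(=O)OC(C)(C)C
Why: Aza-Michael mono-addition of the primary amine to the acrylate, then carbamoylation in the same pot traps the secondary amine before a second addition.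

Step 14
Reactants: 20
Product: 21 methyl 3-[(3-aminopropyl)(tert-butoxycarbonyl)amino]propanoate
Conditions: H2 (1 atm), Pd/C, MeOH, rt; used directly
Reagents that add atoms: none
Why: Hydrogenolysis of the benzyl carbamate leaves the Boc group and the methyl ester untouched.

Step 15
Reactants: 21; 22 (2Z)-3-iodoprop-2-enoic acid
Product: 23 methyl 3-[(tert-butoxycarbonyl){3-[(2Z)-3-iodoprop-2-enamido]propyl}amino]propanoate
Conditions: DIC, HOBt, CH2Cl2, 0 °C
Reagents that add atoms: none
Why: Carbodiimide amide coupling at 0 °C, where N-acylation should outrun addition–elimination at the β-iodide and the Z geometry is retained.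

Step 16
Reactants: 17; 23
Product: 24 seco dimethyl ester: methyl 3-{[(2Z)-3-[(3R,4aR,9bS)-3-[(tert-butyldimethylsilyl)oxy]-8-[(1Z)-3-({3-[(tert-butoxycarbonyl)(3-methoxy-3-oxopropyl)amino]propyl}amino)-3-oxoprop-1-en-1-yl]-1,2,3,4,4a,9b-hexahydrodibenzo[b,d]furan-9b-yl]prop-2-enoyl]amino}propanoate
Conditions: Pd(dppf)Cl2 (cat.), aq. K3PO4, THF, rt → 40 °C
Reagents that add atoms: none
Why: Suzuki–Miyaura coupling of the aryl boronate with the Z-vinyl iodide, whose oxidative addition and reductive elimination are stereoretentive, gives the Z-cinnamamide.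

Step 17
Reactants: 24
Product: 25 seco diacid: the bis(carboxylic acid) corresponding to both methyl esters of 24
Conditions: LiOH·H2O, THF/H2O, 0 °C → rt; aq. HCl to pH 3–4 at 0 °C
Reagents that add atoms: lithium hydroxide [Li+].[OH-]
Why: Saponification of two unhindered aliphatic methyl esters, under which Boc, silyl ether and both Z-enamides are stable.

Step 18
Reactants: 25
Product: 26 bis(1,3-dioxoisoindolin-2-yl) ester of 25
Conditions: N-hydroxyphthalimide (2.2 equiv), DIC (2.2 equiv), DMAP (cat.), CH2Cl2, rt; rapid filtration through silica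
Reagents that add atoms: N-hydroxyphthalimide ON1C(=O)c2ccccc2C1=O
Why: Steglich-type esterification converts both carboxylic acids into redox-active esters.

Step 19
Reactants: 26
Product: 27 N-Boc O-TBS macrocycle: the 20-membered bis-(Z)-enamide lactam carrying Boc on the central nitrogen and TBS on the C3 oxygen
Conditions: NiCl2·6H2O (30 mol%), 2,2':6',2''-terpyridine (30 mol%), NaI, DMF, Mg anode/reticulated vitreous carbon cathode, undivided cell, constant current (ca. 3 F/mol), rt; 26 added by syringe pump (final ≤ 2 mM); aq. NH4Cl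
Reagents that add atoms: none
Why: Proposed new method: cathodically generated low-valent nickel–terpyridine (monovalent/zerovalent nickel) reduces one N-acyloxyphthalimide of 26 by single-electron transfer, N–O cleavage and loss of CO2 give a primary β-amidoalkyl radical that is captured at nickel, the second redox-active ester of the same molecule is activated in the same way, and reductive elimination from the dialkyl trivalent nickel forges the CH2–CH2 bond. The closest known reaction type is the intermolecular nickel-electrocatalytic doubly decarboxylative C(sp3)–C(sp3) coupling of two redox-active esters (the reductive counterpart of a mixed Kolbe coupling); new here is its intramolecular use as a macrocyclization on a substrate carrying two Z-enamides. One ring is closed, the 20-membered lactam ring, by end-to-end C(sp3)–C(sp3) reductive elimination from a 21-membered nickelacycle, so no exo/endo mode applies and no stereocentre is formed. The step needs ring closure to win over oligomerization and over hydrogen-atom quenching, and the two Z-acrylamides must neither trap radicals nor isomerize. This should be secured by slow addition into the cell (low stationary concentration, while the tether turns the otherwise statistical hetero-coupling into an intramolecular event), by the rigid cis-fused tricycle whose two Z-alkene arms point both chain ends to the same side, and by the fact that both radicals are unstabilized primary radicals that nickel captures faster than they add to β-substituted acrylamides. The trans secondary-amide rotamer also holds the N–CH2–CH2 radical away from its own C=C, so 5-exo or 6-endo self-trapping is disfavoured, and the cathode works far positive of the reduction potential of a cinnamamide.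

Step 20
Reactants: 27
Product: 28 CNP0243477.1
Conditions: HCl (3 M in MeOH), 0 °C → rt; then aq. NaHCO3
Reagents that add atoms: none
Why: Acidolysis removes the Boc carbamate and the secondary silyl ether in one operation, while the amine stays protonated and so cannot add to the enamides.

**Compound list**

1 | 2-(5-bromo-2-methoxyphenyl)acetonitrile | N#CCc1cc(Br)ccc1OC | starting material
2 | methyl acrylate | C=CC(=O)OC | starting material
3 | dimethyl 4-(5-bromo-2-methoxyphenyl)-4-cyanoheptanedioate | COC(=O)CCC(C#N)(CCC(=O)OC)c1cc(Br)ccc1OC | intermediate (not isolated)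
4 | methyl 5-(5-bromo-2-methoxyphenyl)-5-cyano-2-oxocyclohexane-1-carboxylate (keto/enol and diastereomer mixture) | COC(=O)C1CC(C#N)(c2cc(Br)ccc2OC)CCC1=O | intermediate
5 | 1-(5-bromo-2-methoxyphenyl)-4-oxocyclohexane-1-carbonitrile | N#CC1(CCC(=O)CC1)c1cc(Br)ccc1OC | intermediate
6 | 1-(5-bromo-2-methoxyphenyl)-4-oxocyclohexa-2,5-diene-1-carbonitrile | N#CC1(C=CC(=O)C=C1)c1cc(Br)ccc1OC | intermediate
7 | (1R)-1-(5-bromo-2-methoxyphenyl)-4-oxocyclohex-2-ene-1-carbonitrile | N#C[C@]1(C=CC(=O)CC1)c1cc(Br)ccc1OC | intermediate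
8 | (1R)-1-(5-bromo-2-hydroxyphenyl)-4-oxocyclohex-2-ene-1-carbonitrile | N#C[C@]1(C=CC(=O)CC1)c1cc(Br)ccc1O | intermediate (not isolated)
9 | (4aR,9bR)-8-bromo-3-oxo-1,2,3,4,4a,9b-hexahydrodibenzo[b,d]furan-9b-carbonitrile (cis-fused) | N#C[C@]23CCC(=O)C[C@H]2Oc2ccc(Br)cc23 | intermediate
10 | (3R,4aR,9bR)-8-bromo-3-hydroxy-1,2,3,4,4a,9b-hexahydrodibenzo[b,d]furan-9b-carbonitrile (OH cis to the ring oxygen) | N#C[C@]23CC[C@@H](O)C[C@H]2Oc2ccc(Br)cc23 | intermediate
11 | (3R,4aR,9bR)-8-bromo-3-[(tert-butyldimethylsilyl)oxy]-1,2,3,4,4a,9b-hexahydrodibenzo[b,d]furan-9b-carbonitrile | N#C[C@]23CC[C@@H](O[Si](C)(C)C(C)(C)C)C[C@H]2Oc2ccc(Br)cc23 | intermediate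
12 | (3R,4aR,9bS)-8-bromo-3-[(tert-butyldimethylsilyl)oxy]-1,2,3,4,4a,9b-hexahydrodibenzo[b,d]furan-9b-carbaldehyde | O=C[C@]23CC[C@@H](O[Si](C)(C)C(C)(C)C)C[C@H]2Oc2ccc(Br)cc23 | intermediate
13 | methyl (2Z)-3-[(3R,4aR,9bS)-8-bromo-3-[(tert-butyldimethylsilyl)oxy]-1,2,3,4,4a,9b-hexahydrodibenzo[b,d]furan-9b-yl]prop-2-enoate | COC(=O)/C=C\[C@]23CC[C@@H](O[Si](C)(C)C(C)(C)C)C[C@H]2Oc2ccc(Br)cc23 | intermediate
14 | (2Z)-3-[(3R,4aR,9bS)-8-bromo-3-[(tert-butyldimethylsilyl)oxy]-1,2,3,4,4a,9b-hexahydrodibenzo[b,d]furan-9b-yl]prop-2-enoic acid | OC(=O)/C=C\[C@]23CC[C@@H](O[Si](C)(C)C(C)(C)C)C[C@H]2Oc2ccc(Br)cc23 | intermediate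
15 | methyl 3-aminopropanoate hydrochloride | COC(=O)CCN.Cl | starting material
16 | methyl 3-{[(2Z)-3-[(3R,4aR,9bS)-8-bromo-3-[(tert-butyldimethylsilyl)oxy]-1,2,3,4,4a,9b-hexahydrodibenzo[b,d]furan-9b-yl]prop-2-enoyl]amino}propanoate | COC(=O)CCNC(=O)/C=C\[C@]23CC[C@@H](O[Si](C)(C)C(C)(C)C)C[C@H]2Oc2ccc(Br)cc23 | intermediate
17 | 8-(4,4,5,5-tetramethyl-1,3,2-dioxaborolan-2-yl) analogue of 16 (aryl pinacol boronate) | COC(=O)CCNC(=O)/C=C\[C@]23CC[C@@H](O[Si](C)(C)C(C)(C)C)C[C@H]2Oc2ccc(B4OC(C)(C)C(C)(C)O4)cc23 | intermediate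
18 | benzyl (3-aminopropyl)carbamate | NCCCNC(=O)OCc1ccccc1 | starting material
19 | methyl 3-[(3-{[(benzyloxy)carbonyl]amino}propyl)amino]propanoate | COC(=O)CCNCCCNC(=O)OCc1ccccc1 | intermediate (not isolated)
20 | methyl 3-[(3-{[(benzyloxy)carbonyl]amino}propyl)(tert-butoxycarbonyl)amino]propanoate | COC(=O)CCN(CCCNC(=O)OCc1ccccc1)C(=O)OC(C)(C)C | intermediate
21 | methyl 3-[(3-aminopropyl)(tert-butoxycarbonyl)amino]propanoate | COC(=O)CCN(CCCN)C(=O)OC(C)(C)C | intermediate
22 | (2Z)-3-iodoprop-2-enoic acid | OC(=O)/C=C\I | starting material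
23 | methyl 3-[(tert-butoxycarbonyl){3-[(2Z)-3-iodoprop-2-enamido]propyl}amino]propanoate | COC(=O)CCN(CCCNC(=O)/C=C\I)C(=O)OC(C)(C)C | intermediate
24 | seco dimethyl ester (Z-acrylamide of β-alanine methyl ester at C9b; Z-cinnamamide at C8 carrying the N-Boc-N-(3-methoxy-3-oxopropyl)aminopropyl chain; 3-OTBS) | COC(=O)CCNC(=O)/C=C\[C@]23CC[C@@H](O[Si](C)(C)C(C)(C)C)C[C@H]2Oc2ccc(cc23)/C=C\C(=O)NCCCN(CCC(=O)OC)C(=O)OC(C)(C)C | intermediate
25 | seco diacid (both methyl esters of 24 as CO2H) | OC(=O)CCNC(=O)/C=C\[C@]23CC[C@@H](O[Si](C)(C)C(C)(C)C)C[C@H]2Oc2ccc(cc23)/C=C\C(=O)NCCCN(CCC(=O)O)C(=O)OC(C)(C)C | intermediate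
26 | bis(1,3-dioxoisoindolin-2-yl) ester of 25 | O=C(ON1C(=O)c2ccccc2C1=O)CCNC(=O)/C=C\[C@]23CC[C@@H](O[Si](C)(C)C(C)(C)C)C[C@H]2Oc2ccc(cc23)/C=C\C(=O)NCCCN(CCC(=O)ON2C(=O)c3ccccc3C2=O)C(=O)OC(C)(C)C | intermediate
27 | N-Boc O-TBS macrocycle (20-membered bis-(Z)-enamide lactam; Boc on the central nitrogen; 3-OTBS) | O=C1/C=C\[C@]23CC[C@@H](O[Si](C)(C)C(C)(C)C)C[C@H]2Oc2ccc(cc23)/C=C\C(=O)NCCCN(C(=O)OC(C)(C)C)CCCCN1 | intermediate
28 | CNP0243477.1 (20-membered (Z,Z)-bis-enamide spermidine lactam on the (3R,4aR,9bS)-3-hydroxyhexahydrodibenzofuran) | O=C1/C=C\[C@]23CC[C@@H](O)C[C@H]2Oc2ccc(cc23)/C=C\C(=O)NCCCNCCCCN1 | target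

**Step count and risks**

Total step count: 20 (17 in the main line, 3 for the iodoacrylamide 23).
Longest linear sequence: 17 steps (steps 1–12 and 16–20).

Steps most likely to fail:

1. Step 19 (proposed new method). What may go wrong: intermolecular coupling to oligomers, hydrogen-atom quenching of the alkyl radicals before the second activation, or radical addition to and Z → E isomerization of the enamides. The fallback uses known chemistry, closes the ring at the neighbouring N–CH2 bond, sets out from 14 and comes back at 28. Acid 14 is coupled (DIC, HOBt) with 4-aminobutan-1-ol to the N-(4-hydroxybutyl) Z-acrylamide F1, which is borylated (B2pin2, Pd(dppf)Cl2, KOAc) to the pinacol boronate F2. Excess 1,3-diaminopropane and 2-nitrobenzenesulfonyl chloride give N-(3-aminopropyl)-2-nitrobenzenesulfonamide F3, which is acylated with 22 (DIC, HOBt) to the Z-iodoacrylamide F4. Suzuki–Miyaura coupling of F2 and F4 gives the seco hydroxy sulfonamide F5. Intramolecular Fukuyama–Mitsunobu alkylation (PPh3, diisopropyl azodicarboxylate, toluene/THF, high dilution) gives the N-nosyl macrocycle F6. PhSH/K2CO3 in DMF removes the nosyl group to give the O-silyl macrocyclic amine F7, and HCl/MeOH then gives 28.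

2. Step 4. What may go wrong: insufficient discrimination of the two enantiotopic C=C bonds, or over-reduction back to 5. The fallback sets out from 5 and comes back at 7, bypassing steps 3 and 4. Enantioselective deprotonation of 5 with lithium (R,R)- or (S,S)-bis(1-phenylethyl)amide in the presence of Me3SiCl (THF, −100 °C) gives the (R)-trimethylsilyl enol ether F8, and Saegusa–Ito oxidation (Pd(OAc)2, MeCN) gives 7.

3. Step 9. What may go wrong: slow addition to the hindered α-quaternary aldehyde and erosion of Z selectivity on warming. The fallback sets out from 12 and comes back at 13. Seyferth–Gilbert homologation with the Ohira–Bestmann reagent (dimethyl (1-diazo-2-oxopropyl)phosphonate, K2CO3, MeOH) gives the terminal alkyne F9. Deprotonation with LiN(SiMe3)2 and trapping with methyl chloroformate gives the ynoate F10. Semihydrogenation (H2, Pd/CaCO3 poisoned with Pb(OAc)2, quinoline, EtOAc) gives 13, with the Z geometry fixed by syn addition of hydrogen.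

**Further compounds**

F1 | step 19 | (2Z)-3-[(3R,4aR,9bS)-8-bromo-3-[(tert-butyldimethylsilyl)oxy]-1,2,3,4,4a,9b-hexahydrodibenzo[b,d]furan-9b-yl]-N-(4-hydroxybutyl)prop-2-enamide | OCCCCNC(=O)/C=C\[C@]23CC[C@@H](O[Si](C)(C)C(C)(C)C)C[C@H]2Oc2ccc(Br)cc23
F2 | step 19 | 8-(4,4,5,5-tetramethyl-1,3,2-dioxaborolan-2-yl) analogue of F1 | OCCCCNC(=O)/C=C\[C@]23CC[C@@H](O[Si](C)(C)C(C)(C)C)C[C@H]2Oc2ccc(B4OC(C)(C)C(C)(C)O4)cc23
F3 | step 19 | N-(3-aminopropyl)-2-nitrobenzenesulfonamide | NCCCNS(=O)(=O)c1ccccc1[N+](=O)[O-]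
F4 | step 19 | (2Z)-3-iodo-N-{3-[(2-nitrophenyl)sulfonylamino]propyl}prop-2-enamide | I/C=C\C(=O)NCCCNS(=O)(=O)c1ccccc1[N+](=O)[O-]
F5 | step 19 | seco hydroxy sulfonamide (N-(4-hydroxybutyl) Z-acrylamide at C9b; Z-cinnamamide at C8 carrying the 3-(2-nitrophenylsulfonylamino)propyl chain; 3-OTBS) | OCCCCNC(=O)/C=C\[C@]23CC[C@@H](O[Si](C)(C)C(C)(C)C)C[C@H]2Oc2ccc(cc23)/C=C\C(=O)NCCCNS(=O)(=O)c2ccccc2[N+](=O)[O-]
F6 | step 19 | N-(2-nitrophenylsulfonyl) O-TBS macrocycle | O=C1/C=C\[C@]23CC[C@@H](O[Si](C)(C)C(C)(C)C)C[C@H]2Oc2ccc(cc23)/C=C\C(=O)NCCCN(S(=O)(=O)c2ccccc2[N+](=O)[O-])CCCCN1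
F7 | step 19 | O-TBS ether of the target (free central amine) | O=C1/C=C\[C@]23CC[C@@H](O[Si](C)(C)C(C)(C)C)C[C@H]2Oc2ccc(cc23)/C=C\C(=O)NCCCNCCCCN1
F8 | step 4 | (1R)-1-(5-bromo-2-methoxyphenyl)-4-[(trimethylsilyl)oxy]cyclohex-3-ene-1-carbonitrile | N#C[C@]1(CC=C(O[Si](C)(C)C)CC1)c1cc(Br)ccc1OC
F9 | step 9 | tert-butyl{[(3R,4aR,9bS)-8-bromo-9b-ethynyl-1,2,3,4,4a,9b-hexahydrodibenzo[b,d]furan-3-yl]oxy}dimethylsilane | C#C[C@]23CC[C@@H](O[Si](C)(C)C(C)(C)C)C[C@H]2Oc2ccc(Br)cc23
F10 | step 9 | methyl 3-[(3R,4aR,9bS)-8-bromo-3-[(tert-butyldimethylsilyl)oxy]-1,2,3,4,4a,9b-hexahydrodibenzo[b,d]furan-9b-yl]prop-2-ynoate | COC(=O)C#C[C@]23CC[C@@H](O[Si](C)(C)C(C)(C)C)C[C@H]2Oc2ccc(Br)cc23
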